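**Remark on the chemistry:** the SMILES string defines the target as a 1,2-diarylethane, so it is treated as the bibenzyl 3,3'-dihydroxy-2,6-bis(4-hydroxybenzyl)-5-methoxybibenzyl. Ring A is numbered C1 (bridge) to C6, ring B carries primed locants, and rings C and D are the 4-hydroxyphenyl rings on the C2 and C6 methylene groups.

## Structural features

The target is an achiral bibenzyl made of four benzene rings. Ring A is pentasubstituted: C1 carries the CH2CH2 bridge (Cα on C1, Cβ on C1' of ring B), C2 and C6 each carry a 4-hydroxybenzyl group (rings C and D), C3 a free hydroxyl, C5 a methoxy group, and only C4 bears hydrogen. Ring B is a 3-hydroxyphenyl group. There is no stereocentre, so no stereocentres stand next to each other; the one created on the way (Cα while it carries boron) is removed again. The sensitive parts are the four free phenols (air oxidation, and para-quinone methide formation from the 4-hydroxybenzyl units under acid or oxidants) and the two doubly benzylic CH2 groups, which are acidic towards organolithium bases. The real difficulty is twofold. C1 of ring A is flanked by two benzyl groups and is meta to both ring oxygens, so a bond to it cannot be made by electrophilic substitution and is awkward for cross-coupling at a di-ortho-substituted carbon. In addition, the two ring A oxygens differ (OH at C3, OCH3 at C5) although everything else on ring A is mirror-symmetric, and the other three oxygens must end up free. The key step exploits the C1–Cα–Cβ–C1' bridge: a vinyl unit can be stitched between ring A C1 as nucleophile and ring B C1' as electrophile.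

## Logic of the disconnections

**19 ⇒ 18.** The four phenolic O–H bonds (O3 of ring A, O3' of ring B, O4 of rings C and D) are traced back to O–CH2Ph bonds, while O5 keeps its methyl group. Hydrogenolysis separates benzyl from methyl with no selectivity needed among like groups. A variant of 18 with five methyl ethers and a mirror-symmetric ring A was considered and set aside, because its last step would have to remove four of five methyl groups and stop after one on ring A. The gain is an unambiguous end game. The demand is that ring A carries two different ethers from early on and that every intermediate tolerates aryl benzyl ethers.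

**18 ⇒ 17.** The Cα–H bond is traced back to a Cα–B bond (pinacol boronate). Boron is the trace left by the three-component coupling, and its removal also erases the only stereocentre. Nothing is gained in atoms, but the retron of the key step appears. The demand is C–B protonolysis at a crowded secondary benzylic carbon.

**17 ⇒ 11 + 14 + 13 (through 15 and 16).** The bonds C1–Cα and Cβ–C1' are cut. The hindered C1 is bonded by a shift from boron to carbon instead of by reductive elimination at palladium. The molecule falls into the complete ring A block, a two-carbon linchpin and ring B. The demands are an aryllithium that survives next to two acidic CH2 groups, halide-free cationic palladium, and a metallate shift faster than direct group transfer.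

**13 ⇒ 12.** The S–O bond of the triflate is cut, leading to a phenol that already carries the ring B benzyl ether. The demand is trivial.

**11 ⇒ 10 ⇒ 9 + 6.** The benzylic C–H on the C6 arm is traced back to C–OH, and then the bond between the carbinol carbon and ring D is cut. An aldehyde next to bromine is a natural acceptor for an aryl Grignard reagent, and the resulting diarylmethanol ionises easily for hydride reduction. The demand is that reduction outruns Friedel–Crafts reactions and spares the benzyl ethers and the bromide.

**9 ⇒ 8.** The C6–CHO bond is cut. C6 is para to O3 and ortho to O5, which makes it the most nucleophilic and least enclosed free position. The demand is attack at C6 and not at C4.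

**8 ⇒ 7 ⇒ 4 + 6.** The same pair of cuts is made for the C2 arm and ring C, with the same demands.

**6 ⇒ 5.** The C–Mg bond is traced back to a C–Br bond. Rings C and D are the same aryl unit, so one batch of the organomagnesium reagent serves both arms. The gain is a single bought aryl bromide that already carries the phenol protecting group. The demand is only clean magnesium insertion next to an inert aryl benzyl ether.

**4 ⇒ 3 ⇒ 2.** The O3–benzyl bond is cut, then O3–H is traced back to O3–CH3. The formyl group at C2, needed anyway for the first benzyl group, sits next to O3 and not next to O5, so it can direct removal of exactly that methyl group by chelation. This is where the two ring A oxygens are told apart, at the cheapest point of the route. The demand is demethylation only ortho to the carbonyl.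

**2 ⇒ 1.** The C2–CHO bond is cut. In 1 bromine already occupies the carbon meta to both oxygens, so the position that electrophilic chemistry cannot reach is bought and not made. The demand is formylation next to bromine and not between the two methoxy groups.

## Other disconnections considered

**Alternative 1:** The cut goes through ring A itself, at C1–C6 and C4–C5. In the forward direction the enolate of ester A2 would add in Michael fashion to the β-carbon of the α-benzyl enone A1, and the methyl ketone enolate would then close the ring by Claisen condensation on the ester carbon. This gives dione A3 as a diastereomer mixture, and dehydrogenation would lead to resorcinol A4.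
- In its favour: every substituent of ring A is fixed by connectivity, so no question of electrophilic regiochemistry arises. On that point it is better than the chosen plan, which depends on step 7. No transition metal is needed, and the diastereomers of A3 are irrelevant, as is the single stereocentre of the chosen plan.
- Against it: A1 is a trisubstituted β-alkyl enone with acidic methyl and γ-hydrogens, and the enolate of A2 is a hard base. Proton transfer, 1,2-addition and self-condensation of A2 should compete with conjugate addition at a β-carbon shielded by the α-benzyl group.
- The aromatisation of A3 is an oxidation harsher than anything in the chosen route and endangers the benzylic positions.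
- A4 is mirror-symmetric, so the C3/C5 oxygen difference needs a statistical monomethylation or an aromatisation with iodine in methanol, and the three anisole ethers still have to be cleaved beside the ring A methyl ether.
- Comparison: it would be shorter (about eight steps against thirteen) and structurally more secure for the ring A pattern, but mechanistically less secure at its key step and at the oxidation-state adjustment.

**Alternative 2:** The cut is at the two bonds between the benzylic carbons on C2 and C6 and rings C and D. In the forward direction Pd(OAc)2 with glycine as a transient imine-forming directing group would arylate both ortho methyl groups of aldehyde A5 with 4-iodoanisole A6, giving aldehyde A7. The bridge would then follow by olefination and hydrogenation.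
- In its favour: both diarylmethane bonds are made in one operation, no organolithium is formed next to acidic CH2 groups, and the sequence from A5 is about five steps. On step economy it is clearly the better plan.
- Against it: the formyl carbon of A5 is meta to both methoxy groups and lies between two methyl groups, so A5 itself is not reachable by simple formylation.
- Imine formation at a di-ortho-substituted, electron-rich aldehyde is unfavourable. After the first arylation the new diarylmethane CH2 is a more activated C–H bond than the remaining methyl group, so over-arylation and mono/bis mixtures are to be expected.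
- The divalent/tetravalent palladium cycle needs stoichiometric silver salts in hot acidic medium.
- The symmetric dimethoxy ring A leaves the C3/C5 differentiation to the final deprotection, where the chosen plan is better.
- Comparison: both plans use a preformed ring A and reach C1 through a group meta to the oxygens. The chosen plan makes the diarylmethane bonds by carbonyl additions that are more predictable than a twofold C–H activation, at the price of more steps.

**Alternative 3:** The cut is at C6–C1 and C2–C3 of ring A. In the forward direction the 1,3-dimethoxy-1-silyloxy diene A8, which carries the C6 arylmethyl group, would add to ynone A9. Loss of methanol would aromatise the adduct to the ortho-aroyl phenol A10.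
- In its favour: ring A is produced with all six positions defined and with O3 free and O5 methylated straight from the cycloaddition. On this point it is better than the chosen plan, which spends steps 2 and 3 on the differentiation. Regiochemistry is set electronically, with the nucleophilic diene terminus attacking the β-carbon of the ynone.
- Against it: A8 is a hydrolytically labile ketene acetal whose terminal substituent slows cycloaddition, and A9 is an internal, β-alkyl ynone of modest reactivity. Open-chain Michael-type addition and desilylation should therefore compete at the temperatures required.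
- The hindered ortho-hydroxy diaryl ketone of A10 must still be reduced to CH2, and three anisole ethers must be removed beside the ring A methyl ether.
- Comparison: the step count would be lower (about eight to nine against thirteen). Ring construction is more elegant, but the key step is less certain than a coupling in which the crowded bond is formed by an intramolecular shift.

Key step: step 11

## Route

**Step 1**
Reactants: 1 1-bromo-3,5-dimethoxybenzene
Product: 2 2-bromo-4,6-dimethoxybenzaldehyde
Conditions: POCl3, DMF, 0 °C → 90 °C; then ice/H2O
Reagents that add atoms: N,N-dimethylformamide, CN(C)C=O; water, O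
Why: Vilsmeier–Haack formylation; the chloroiminium electrophile attacks the position para to one methoxy group and ortho to the other (next to bromine) in preference to the enclosed position between the two methoxy groups, and aqueous work-up liberates the aldehyde.

**Step 2**
Reactants: 2 2-bromo-4,6-dimethoxybenzaldehyde
Product: 3 2-bromo-6-hydroxy-4-methoxybenzaldehyde
Conditions: BCl3, CH2Cl2, −78 °C → 0 °C; then H2O
Reagents that add atoms: none
Why: Chelation-controlled Lewis acid ether cleavage; boron bridges the formyl oxygen and the neighbouring methoxy oxygen in a six-membered chelate, so chloride removes only the methyl group ortho to the aldehyde, and the para methoxy group (the future C5 methyl ether) cannot chelate and stays.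

**Step 3**
Reactants: 3 2-bromo-6-hydroxy-4-methoxybenzaldehyde
Product: 4 2-(benzyloxy)-6-bromo-4-methoxybenzaldehyde
Conditions: BnBr, K2CO3, DMF, 60 °C
Reagents that add atoms: benzyl bromide, BrCc1ccccc1
Why: Williamson ether synthesis; the acidic, hydrogen-bonded phenol is deprotonated by carbonate and alkylated on oxygen by the reactive benzylic bromide, and nothing else in the molecule is nucleophilic.

**Step 4**
Reactants: 5 1-(benzyloxy)-4-bromobenzene
Product: 6 4-(benzyloxy)phenylmagnesium bromide (one batch, kept as a titrated THF solution under argon and drawn on in steps 5 and 8)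
Conditions: Mg turnings, I2 (cat.), THF, reflux; titration
Reagents that add atoms: magnesium, [Mg]
Why: Grignard reagent formation by insertion of magnesium into the aryl C–Br bond; the aryl benzyl ether is inert to magnesium and to the arylmagnesium species in THF, and a single batch large enough for both additions is prepared.

**Step 5**
Reactants: 4 2-(benzyloxy)-6-bromo-4-methoxybenzaldehyde; 6 4-(benzyloxy)phenylmagnesium bromide
Product: 7 [2-(benzyloxy)-6-bromo-4-methoxyphenyl][4-(benzyloxy)phenyl]methanol (racemic)
Conditions: 6 (THF solution), THF, 0 °C → rt; then aq NH4Cl
Reagents that add atoms: none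
Why: Grignard addition of an arylmagnesium bromide to an aromatic aldehyde; the aryl bromide of 4 does not exchange with an arylmagnesium reagent at this temperature, and the carbinol centre forms as a racemate that is removed in step 6.

**Step 6**
Reactants: 7 [2-(benzyloxy)-6-bromo-4-methoxyphenyl][4-(benzyloxy)phenyl]methanol
Product: 8 1-bromo-3-(benzyloxy)-2-[4-(benzyloxy)benzyl]-5-methoxybenzene
Conditions: Et3SiH, CF3CO2H, CH2Cl2, 0 °C
Reagents that add atoms: none
Why: Ionic hydrogenation; the diarylmethanol ionises readily because the cation is stabilised by the para-benzyloxyphenyl ring and the ortho/para alkoxy groups of ring A, and excess silane traps it before acid can touch the aryl benzyl ethers.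

**Step 7**
Reactants: 8 1-bromo-3-(benzyloxy)-2-[4-(benzyloxy)benzyl]-5-methoxybenzene
Product: 9 4-(benzyloxy)-3-[4-(benzyloxy)benzyl]-2-bromo-6-methoxybenzaldehyde (formyl on ring A C6)
Conditions: POCl3, DMF, 0 °C → 80 °C; then ice/H2O
Reagents that add atoms: N,N-dimethylformamide, CN(C)C=O; water, O
Why: Vilsmeier–Haack formylation; C6 is para to the C3 benzyloxy group and ortho to the C5 methoxy group (the same relationship as in step 1), C4 is enclosed by two alkoxy groups of which the C3 one is pushed towards C4 by the C2 benzyl group, and the 4-benzyloxyphenyl ring is far less nucleophilic than the dialkoxy ring A.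

**Step 8**
Reactants: 9 4-(benzyloxy)-3-[4-(benzyloxy)benzyl]-2-bromo-6-methoxybenzaldehyde; 6 4-(benzyloxy)phenylmagnesium bromide
Product: 10 {4-(benzyloxy)-3-[4-(benzyloxy)benzyl]-2-bromo-6-methoxyphenyl}[4-(benzyloxy)phenyl]methanol (racemic)
Conditions: 6 (THF solution), THF, 0 °C → rt; then aq NH4Cl
Reagents that add atoms: none
Why: Grignard addition as in step 5, with a second portion of the same batch of 6; the aldehyde is flanked by bromine and methoxy but remains accessible to an aryl Grignard reagent, and the racemic carbinol centre is removed in step 9.

**Step 9**
Reactants: 10 {4-(benzyloxy)-3-[4-(benzyloxy)benzyl]-2-bromo-6-methoxyphenyl}[4-(benzyloxy)phenyl]methanol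
Product: 11 1-bromo-3-(benzyloxy)-2,6-bis[4-(benzyloxy)benzyl]-5-methoxybenzene
Conditions: Et3SiH, CF3CO2H, CH2Cl2, 0 °C
Reagents that add atoms: none
Why: Ionic hydrogenation as in step 6; the cation is stabilised by the ortho methoxy and para benzyloxy groups of ring A and by ring D, and silane in excess with acid added last keeps hydride capture ahead of intermolecular alkylation.

**Step 10**
Reactants: 12 3-(benzyloxy)phenol
Product: 13 3-(benzyloxy)phenyl trifluoromethanesulfonate
Conditions: Tf2O, pyridine, CH2Cl2, 0 °C
Reagents that add atoms: trifluoromethanesulfonic anhydride, O=S(=O)(OS(=O)(=O)C(F)(F)F)C(F)(F)F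
Why: O-Sulfonylation of a phenol with triflic anhydride and an amine base, a standard aryl triflate synthesis to which the benzyl ether is inert.

**Step 11**
Reactants: 11 1-bromo-3-(benzyloxy)-2,6-bis[4-(benzyloxy)benzyl]-5-methoxybenzene; 14 vinylboronic acid pinacol ester; 13 3-(benzyloxy)phenyl trifluoromethanesulfonate
Product: 17 2-{1-[3-(benzyloxy)-2,6-bis[4-(benzyloxy)benzyl]-5-methoxyphenyl]-2-[3-(benzyloxy)phenyl]ethyl}-4,4,5,5-tetramethyl-1,3,2-dioxaborolane (racemic), via ring A aryllithium 15 (not isolated), via lithium vinylboron ate complex 16 (not isolated)
Conditions: t-BuLi (2.0 equiv), THF/Et2O, −78 °C; then 14, −78 °C → rt; solvent exchange to THF; NaOTf, Pd(OAc)2 (cat.), bisphosphine ligand MandyPhos (cat.), 13, 60 °C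
Reagents that add atoms: none
Why: Conjunctive cross-coupling, the closest known reaction type being the palladium-catalysed three-component coupling of aryllithium-derived vinylboron ate complexes with aryl triflates. Bromine–lithium exchange at −78 °C gives 15, which adds to the vacant orbital on boron of 14 to give the four-coordinate boronate 16. Zerovalent palladium, formed from Pd(OAc)2 and the bisphosphine, inserts into the C–O bond of 13; the resulting cationic arylpalladium triflate binds the vinyl group of 16, which triggers migration of the ring A aryl group from boron to Cα while palladium bonds to Cβ, and reductive elimination then joins Cβ to C1' of ring B. No ring is closed. The new stereocentre at Cα needs no control (the ligand may be used as either enantiomer or as the racemate) and is removed in step 12. The selectivity needed is metallate shift over direct Suzuki-type transfer of a group from boron and over β-hydride elimination from the alkylpalladium intermediate. Removal of bromide as NaBr keeps palladium cationic and alkene-binding, the di-ortho-substituted ring A carbon is a poor partner for transmetalation but migrates readily inside the ate complex, and the wide-bite-angle ligand accelerates reductive elimination. The crowded C1 is thus bonded at boron by an intramolecular shift and never has to pass through palladium.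

**Step 12**
Reactants: 17 2-{1-[3-(benzyloxy)-2,6-bis[4-(benzyloxy)benzyl]-5-methoxyphenyl]-2-[3-(benzyloxy)phenyl]ethyl}-4,4,5,5-tetramethyl-1,3,2-dioxaborolane
Product: 18 3,3'-bis(benzyloxy)-2,6-bis[4-(benzyloxy)benzyl]-5-methoxybibenzyl
Conditions: TBAF·3H2O, toluene, 80 °C
Reagents that add atoms: none
Why: Fluoride-promoted protodeboronation; fluoride adds to boron and the benzylic C–B bond of the resulting four-coordinate boronate is protonated by the water of hydration, a protonolysis known for benzylic pinacol boronates (a secondary centre needs this more forcing fluoride source and heat), and aryl ethers are inert to it.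

**Step 13**
Reactants: 18 3,3'-bis(benzyloxy)-2,6-bis[4-(benzyloxy)benzyl]-5-methoxybibenzyl
Product: 19 3,3'-dihydroxy-2,6-bis(4-hydroxybenzyl)-5-methoxybibenzyl
Conditions: H2 (1 atm), Pd/C, EtOAc/MeOH, rt
Reagents that add atoms: none
Why: Catalytic hydrogenolysis of aryl benzyl ethers; the four O–CH2Ph bonds are cleaved while the aryl methyl ether, the diarylmethane CH2 groups and the bibenzyl bridge are stable, so the C3/C5 oxygen pattern installed in step 2 is revealed without any selectivity problem.

## Compound list

1 | 1-bromo-3,5-dimethoxybenzene | COc1cc(Br)cc(OC)c1 | starting material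
2 | 2-bromo-4,6-dimethoxybenzaldehyde | COc1cc(OC)c(C=O)c(Br)c1 | intermediate
3 | 2-bromo-6-hydroxy-4-methoxybenzaldehyde | COc1cc(O)c(C=O)c(Br)c1 | intermediate
4 | 2-(benzyloxy)-6-bromo-4-methoxybenzaldehyde | COc1cc(OCc2ccccc2)c(C=O)c(Br)c1 | intermediate
5 | 1-(benzyloxy)-4-bromobenzene | Brc1ccc(OCc2ccccc2)cc1 | starting material
6 | 4-(benzyloxy)phenylmagnesium bromide (THF solution) | Br[Mg]c1ccc(OCc2ccccc2)cc1 | intermediate
7 | [2-(benzyloxy)-6-bromo-4-methoxyphenyl][4-(benzyloxy)phenyl]methanol (racemic) | COc1cc(OCc2ccccc2)c(C(O)c2ccc(OCc3ccccc3)cc2)c(Br)c1 | intermediate
8 | 1-bromo-3-(benzyloxy)-2-[4-(benzyloxy)benzyl]-5-methoxybenzene | COc1cc(OCc2ccccc2)c(Cc2ccc(OCc3ccccc3)cc2)c(Br)c1 | intermediate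
9 | 4-(benzyloxy)-3-[4-(benzyloxy)benzyl]-2-bromo-6-methoxybenzaldehyde | COc1cc(OCc2ccccc2)c(Cc2ccc(OCc3ccccc3)cc2)c(Br)c1C=O | intermediate
10 | {4-(benzyloxy)-3-[4-(benzyloxy)benzyl]-2-bromo-6-methoxyphenyl}[4-(benzyloxy)phenyl]methanol (racemic) | COc1cc(OCc2ccccc2)c(Cc2ccc(OCc3ccccc3)cc2)c(Br)c1C(O)c1ccc(OCc2ccccc2)cc1 | intermediate
11 | 1-bromo-3-(benzyloxy)-2,6-bis[4-(benzyloxy)benzyl]-5-methoxybenzene | COc1cc(OCc2ccccc2)c(Cc2ccc(OCc3ccccc3)cc2)c(Br)c1Cc1ccc(OCc2ccccc2)cc1 | intermediate
12 | 3-(benzyloxy)phenol | Oc1cccc(OCc2ccccc2)c1 | starting material
13 | 3-(benzyloxy)phenyl trifluoromethanesulfonate | O=S(=O)(Oc1cccc(OCc2ccccc2)c1)C(F)(F)F | intermediate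
14 | vinylboronic acid pinacol ester (2-ethenyl-4,4,5,5-tetramethyl-1,3,2-dioxaborolane) | C=CB1OC(C)(C)C(C)(C)O1 | starting material
15 | {3-(benzyloxy)-2,6-bis[4-(benzyloxy)benzyl]-5-methoxyphenyl}lithium (not isolated) | COc1cc(OCc2ccccc2)c(Cc2ccc(OCc3ccccc3)cc2)c([Li])c1Cc1ccc(OCc2ccccc2)cc1 | intermediate
16 | lithium {3-(benzyloxy)-2,6-bis[4-(benzyloxy)benzyl]-5-methoxyphenyl}(ethenyl)(pinacolato)borate (not isolated) | [Li+].COc1cc(OCc2ccccc2)c(Cc2ccc(OCc3ccccc3)cc2)c([B-]2(C=C)OC(C)(C)C(C)(C)O2)c1Cc1ccc(OCc2ccccc2)cc1 | intermediate
17 | 2-{1-[3-(benzyloxy)-2,6-bis[4-(benzyloxy)benzyl]-5-methoxyphenyl]-2-[3-(benzyloxy)phenyl]ethyl}-4,4,5,5-tetramethyl-1,3,2-dioxaborolane (racemic at Cα, configuration of no consequence) | COc1cc(OCc2ccccc2)c(Cc2ccc(OCc3ccccc3)cc2)c(C(Cc2cccc(OCc3ccccc3)c2)B2OC(C)(C)C(C)(C)O2)c1Cc1ccc(OCc2ccccc2)cc1 | intermediate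
18 | 3,3'-bis(benzyloxy)-2,6-bis[4-(benzyloxy)benzyl]-5-methoxybibenzyl | COc1cc(OCc2ccccc2)c(Cc2ccc(OCc3ccccc3)cc2)c(CCc2cccc(OCc3ccccc3)c2)c1Cc1ccc(OCc2ccccc2)cc1 | intermediate
19 | 3,3'-dihydroxy-2,6-bis(4-hydroxybenzyl)-5-methoxybibenzyl | COc1cc(O)c(Cc2ccc(O)cc2)c(CCc2cccc(O)c2)c1Cc1ccc(O)cc1 | target

## Step count and least certain steps

Total: 13 steps. Longest linear sequence: 11 steps (steps 1–3, 5–9 and 11–13); steps 4 and 10 are one-step side branches. Should 2 be bought, step 1 falls away.

**Step 11 (key step).**
- What may go wrong: proton transfer from the doubly benzylic CH2 groups to the aryllithium before boron capture. Both ortho substituents of 15 carry such hydrogens, and the diarylmethyl anion is far more stable than the aryl anion.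
- Further hazards: slow ate-complex formation at the crowded carbon; poisoning of the cationic palladium by residual bromide; direct group transfer or β-hydride elimination in place of the shift.
- Fallback (from 11, returning at 19): the bridge is built by carbonyl olefination instead. Bromine–lithium exchange with n-BuLi at −78 °C and an immediate quench with DMF should give 3-(benzyloxy)-2,6-bis[4-(benzyloxy)benzyl]-5-methoxybenzaldehyde F1. Wittig olefination with [3-(benzyloxy)benzyl]triphenylphosphonium bromide F2 (made from 3-(benzyloxy)benzyl bromide and PPh3) and KOt-Bu should give the stilbene 3-(benzyloxy)-2,6-bis[4-(benzyloxy)benzyl]-1-{2-[3-(benzyloxy)phenyl]ethenyl}-5-methoxybenzene F3 as an E/Z mixture. Hydrogenation over Pd/C would then saturate the alkene and remove the four benzyl groups in one operation, giving 19.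

**Step 12.**
- What may go wrong: sluggish protonolysis of the C–B bond. Ring A is electron-rich and twisted out of conjugation by its two ortho substituents, so it stabilises the developing benzylic carbanion poorly, and oxidation by adventitious oxygen may then compete.
- Fallback (from 17, returning at 18): boron is replaced by oxygen and the oxygen is removed by a radical path. Oxidation with NaBO3·4H2O in THF/H2O should give 1-[3-(benzyloxy)-2,6-bis[4-(benzyloxy)benzyl]-5-methoxyphenyl]-2-[3-(benzyloxy)phenyl]ethanol F4 (racemic). Treatment with NaH, CS2 and MeI should give the xanthate O-{1-[3-(benzyloxy)-2,6-bis[4-(benzyloxy)benzyl]-5-methoxyphenyl]-2-[3-(benzyloxy)phenyl]ethyl} S-methyl carbonodithioate F5. Barton–McCombie reduction with Bu3SnH and AIBN in toluene at 80 °C, through the secondary benzylic radical, should give 18.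

**Step 7.**
- What may go wrong: electrophilic attack at C4 between the two alkoxy groups, or a slow reaction next to bromine during which hot acidic medium starts to cleave a benzyl ether. Both free positions of ring A are activated and differ only in para versus ortho activation and in crowding.
- Fallback (from 8, returning at 10): the polarity of the C6 arm is reversed. Iodination with N-iodosuccinimide and catalytic CF3CO2H in MeCN at rt, a milder and sterically more discriminating electrophile, should give 1-bromo-3-(benzyloxy)-2-[4-(benzyloxy)benzyl]-6-iodo-5-methoxybenzene F6, from which a regioisomer could be removed by crystallisation. Iodine–magnesium exchange with i-PrMgCl·LiCl at −20 °C (selective for iodine over bromine) and addition of the arylmagnesium species to 4-(benzyloxy)benzaldehyde should give carbinol 10 directly.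

**Step 9.**
- What may go wrong: intermolecular Friedel–Crafts alkylation by the diarylmethyl cation or acid-induced loss of a benzyl ether before hydride delivery. The cation is generated in a crowded pocket between bromine and methoxy, where hydride transfer from silicon is slowed, and electron-rich rings are abundant.
- Fallback (from 9, returning at 11): the carbinol and the acid are avoided altogether. Condensation of 9 with 4-methylbenzenesulfonohydrazide in MeOH should give the tosylhydrazone N'-({4-(benzyloxy)-3-[4-(benzyloxy)benzyl]-2-bromo-6-methoxyphenyl}methylidene)-4-methylbenzenesulfonohydrazide F7. Transition-metal-free reductive coupling of F7 with 4-(benzyloxy)phenylboronic acid (K2CO3, dioxane, 110 °C) should give the diarylmethane 11 with loss of nitrogen and sulfinate, leaving the aryl bromide untouched.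

## Further compounds

F1 | step 11 | 3-(benzyloxy)-2,6-bis[4-(benzyloxy)benzyl]-5-methoxybenzaldehyde | COc1cc(OCc2ccccc2)c(Cc2ccc(OCc3ccccc3)cc2)c(C=O)c1Cc1ccc(OCc2ccccc2)cc1
F2 | step 11 | [3-(benzyloxy)benzyl]triphenylphosphonium bromide | [Br-].c1ccc(COc2cccc(C[P+](c3ccccc3)(c3ccccc3)c3ccccc3)c2)cc1
F3 | step 11 | 3-(benzyloxy)-2,6-bis[4-(benzyloxy)benzyl]-1-{2-[3-(benzyloxy)phenyl]ethenyl}-5-methoxybenzene (E/Z mixture) | COc1cc(OCc2ccccc2)c(Cc2ccc(OCc3ccccc3)cc2)c(C=Cc2cccc(OCc3ccccc3)c2)c1Cc1ccc(OCc2ccccc2)cc1
F4 | step 12 | 1-[3-(benzyloxy)-2,6-bis[4-(benzyloxy)benzyl]-5-methoxyphenyl]-2-[3-(benzyloxy)phenyl]ethanol (racemic) | COc1cc(OCc2ccccc2)c(Cc2ccc(OCc3ccccc3)cc2)c(C(O)Cc2cccc(OCc3ccccc3)c2)c1Cc1ccc(OCc2ccccc2)cc1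
F5 | step 12 | O-{1-[3-(benzyloxy)-2,6-bis[4-(benzyloxy)benzyl]-5-methoxyphenyl]-2-[3-(benzyloxy)phenyl]ethyl} S-methyl carbonodithioate (racemic) | COc1cc(OCc2ccccc2)c(Cc2ccc(OCc3ccccc3)cc2)c(C(Cc2cccc(OCc3ccccc3)c2)OC(=S)SC)c1Cc1ccc(OCc2ccccc2)cc1
F6 | step 7 | 1-bromo-3-(benzyloxy)-2-[4-(benzyloxy)benzyl]-6-iodo-5-methoxybenzene | COc1cc(OCc2ccccc2)c(Cc2ccc(OCc3ccccc3)cc2)c(Br)c1I
F7 | step 9 | (E)-N'-({4-(benzyloxy)-3-[4-(benzyloxy)benzyl]-2-bromo-6-methoxyphenyl}methylidene)-4-methylbenzenesulfonohydrazide | COc1cc(OCc2ccccc2)c(Cc2ccc(OCc3ccccc3)cc2)c(Br)c1/C=N/NS(=O)(=O)c1ccc(C)cc1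
A1 | alternative 1 | (E)-3-(4-methoxybenzyl)-6-(3-methoxyphenyl)hex-3-en-2-one | CC(=O)/C(Cc1ccc(OC)cc1)=C/CCc1cccc(OC)c1
A2 | alternative 1 | methyl 3-(4-methoxyphenyl)propanoate | COC(=O)CCc1ccc(OC)cc1
A3 | alternative 1 | 4,6-bis(4-methoxybenzyl)-5-[2-(3-methoxyphenyl)ethyl]cyclohexane-1,3-dione (diastereomer mixture) | O=C1CC(=O)C(Cc2ccc(OC)cc2)C(CCc2cccc(OC)c2)C1Cc1ccc(OC)cc1
A4 | alternative 1 | 4,6-bis(4-methoxybenzyl)-5-[2-(3-methoxyphenyl)ethyl]benzene-1,3-diol | Oc1cc(O)c(Cc2ccc(OC)cc2)c(CCc2cccc(OC)c2)c1Cc1ccc(OC)cc1
A5 | alternative 2 | 3,5-dimethoxy-2,6-dimethylbenzaldehyde | COc1cc(OC)c(C)c(C=O)c1C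
A6 | alternative 2 | 4-iodoanisole | COc1ccc(I)cc1
A7 | alternative 2 | 3,5-dimethoxy-2,6-bis(4-methoxybenzyl)benzaldehyde | COc1cc(OC)c(Cc2ccc(OC)cc2)c(C=O)c1Cc1ccc(OC)cc1
A8 | alternative 3 | 1,3-dimethoxy-5-(4-methoxyphenyl)-1-(trimethylsilyloxy)penta-1,3-diene (mixture of geometric isomers) | COC(O[Si](C)(C)C)=CC(OC)=CCc1ccc(OC)cc1
A9 | alternative 3 | 1-(4-methoxyphenyl)-5-(3-methoxyphenyl)pent-2-yn-1-one | COc1ccc(cc1)C(=O)C#CCCc1cccc(OC)c1
A10 | alternative 3 | {2-hydroxy-4-methoxy-5-(4-methoxybenzyl)-6-[2-(3-methoxyphenyl)ethyl]phenyl}(4-methoxyphenyl)methanone | COc1cc(O)c(C(=O)c2ccc(OC)cc2)c(CCc2cccc(OC)c2)c1Cc1ccc(OC)cc1
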